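**Plan**

Units, read from the left of the SMILES: A orsellinoyl, B (R)-3-oxybutanoyl, C 2,4-dihydroxy-6-[(R)-2-oxypropyl]benzoyl, D (R)-3-oxybutanoyl, E 5-[(R)-2-oxypropyl]resorcinol.
Enabling feature: ring C with its carboxyl carbon is a coiled 3,5,7-trioxoalkanoate (carboxyl = chain C1, ring carbons = chain C2–C7, phenol oxygens on C3 and C5). Its C7–C8–C9(O)–CH3 part is a further (R)-3-acyloxybutanoyl group, the same building block as B and D.
Cuts: first, together, the acyl C–O bond of the C–D ester and the arene C1–C6 bond of ring C (chain C2–C7), giving diketo-dioxinone 21 (A–B) and alcohol 30 (D–E). Then chain bonds C6–C7 and C4–C5, the ester bonds A–B, B–C and D–E, and the aryl–CH2 bond of E.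
Forward: A is esterified with B and B with a third hydroxybutanoate; this triester acid is C-acylated onto keto-dioxinone ester 17 and decarboxylated to 21. E comes from an aryl Grignard reagent and is joined to D. Then 21 and 30 are united while ring C, the only ring built, forms, and hydrogenolysis finishes the route.
Stereochemistry: all four centres are R and are bought, B, C and D from methyl (R)-3-hydroxybutanoate and E from (R)-propylene oxide. No step breaks a bond at any of them.

Key step: step 18

Remark: polycarbonyl compounds are drawn as keto tautomers. The enolisable methine carbons of 19, 20 and 33 and the carbinol carbon of 33 carry no descriptor because they are labile or transient and are gone after step 18. The aromatisation is balanced with loss of one molecule of water.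

**Route**

Step 1
Reactants: 1 orsellinic acid (2,4-dihydroxy-6-methylbenzoic acid)
Product: 2 benzyl 2,4-bis(benzyloxy)-6-methylbenzoate
Conditions: BnBr (3.5 equiv), K2CO3, DMF, rt → 50 °C
Reagents that add atoms: benzyl bromide, BrCc1ccccc1
Why: Williamson etherification of both phenols and SN2 alkylation of the carboxylate run in one pot, and the carboxylate should react first, so the decarboxylation-prone free acid is consumed before warming.

Step 2
Reactants: 2 benzyl 2,4-bis(benzyloxy)-6-methylbenzoate
Product: 3 2,4-bis(benzyloxy)-6-methylbenzoic acid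
Conditions: KOH, DMSO/H2O, 90 °C; then aq. HCl
Reagents that add atoms: potassium hydroxide, [K+].[OH-]
Why: Saponification of the di-ortho-substituted benzoate needs forcing conditions, which are harmless here because aryl benzyl ethers are the only other functions present.

Step 3
Reactants: 4 methyl (R)-3-hydroxybutanoate
Product: 5 allyl (R)-3-hydroxybutanoate
Conditions: allyl alcohol (solvent), Ti(OiPr)4 (5 mol %), reflux, MeOH distilled off
Reagents that add atoms: allyl alcohol, C=CCO
Why: Titanate-catalysed transesterification is neutral and exchanges only the acyl–oxygen bond, so the carbinol centre stays R and no dehydration is expected.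

Step 4
Reactants: 3 2,4-bis(benzyloxy)-6-methylbenzoic acid; 5 allyl (R)-3-hydroxybutanoate
Product: 7 allyl (3R)-3-[2,4-bis(benzyloxy)-6-methylbenzoyloxy]butanoate, via aroyl chloride 6 (not isolated)
Conditions: (COCl)2, DMF (cat.), CH2Cl2, 0 °C → rt, evaporate; then 5, Et3N, DMAP, CH2Cl2, 0 → 40 °C
Reagents that add atoms: none
Why: Acyl substitution on the acid chloride under DMAP nucleophilic catalysis should overcome the di-ortho hindrance (no α-hydrogen, hence no ketene pathway), and only the O–H bond of 5 breaks, so the R centre of unit B is carried over.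

Step 5
Reactants: 7 allyl (3R)-3-[2,4-bis(benzyloxy)-6-methylbenzoyloxy]butanoate
Product: 8 (3R)-3-[2,4-bis(benzyloxy)-6-methylbenzoyloxy]butanoic acid
Conditions: Pd(PPh3)4 (5 mol %), morpholine, THF, rt; dil. HCl wash
Reagents that add atoms: none
Why: In this Tsuji–Trost deallylation Pd(0) ionises only the allyl ester and morpholine takes up the π-allyl fragment, under near-neutral conditions that spare the benzyl ethers, the aryl ester and the β-acyloxy ester.

Step 6
Reactants: 8 (3R)-3-[2,4-bis(benzyloxy)-6-methylbenzoyloxy]butanoic acid; 5 allyl (R)-3-hydroxybutanoate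
Product: 10 allyl (3R)-3-{(3R)-3-[2,4-bis(benzyloxy)-6-methylbenzoyloxy]butanoyloxy}butanoate, via acyl chloride 9 (not isolated)
Conditions: (COCl)2, DMF (cat.), CH2Cl2, 0 °C → rt, evaporate; then 5, pyridine, CH2Cl2, −78 → 0 °C
Reagents that add atoms: none
Why: Acid chloride/pyridine esterification at low temperature is the usual way of joining 3-hydroxybutanoate units while holding back E1cB loss of the β-acyloxy group, and the second R centre (the future side-chain carbon of unit C) arrives intact with 5.

Step 7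
Reactants: 10 allyl (3R)-3-{(3R)-3-[2,4-bis(benzyloxy)-6-methylbenzoyloxy]butanoyloxy}butanoate
Product: 11 (3R)-3-{(3R)-3-[2,4-bis(benzyloxy)-6-methylbenzoyloxy]butanoyloxy}butanoic acid
Conditions: Pd(PPh3)4 (5 mol %), morpholine, THF, rt; dil. HCl wash
Reagents that add atoms: none
Why: The same Tsuji–Trost deallylation as in step 5 should pick out the terminal allyl ester, since the two inner esters cannot form a π-allyl complex.

Step 8
Reactants: 12 Meldrum's acid (2,2-dimethyl-1,3-dioxane-4,6-dione)
Product: 13 allyl hydrogen malonate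
Conditions: allyl alcohol (1.05 equiv), PhMe, reflux
Reagents that add atoms: allyl alcohol, C=CCO
Why: Alcoholysis of Meldrum's acid (acyl substitution with ring opening and loss of acetone) is the standard entry to malonic half esters.

Step 9
Reactants: 13 allyl hydrogen malonate; 14 2,2,6-trimethyl-4H-1,3-dioxin-4-one
Product: 17 allyl 4-(2,2-dimethyl-4-oxo-4H-1,3-dioxin-6-yl)-3-oxobutanoate, via allyl malonyl chloride 15 (not isolated), via lithium dienolate 16 (not isolated)
Conditions: 13, (COCl)2, DMF (cat.), CH2Cl2, 0 °C → rt, evaporate; 14 (2 equiv), LiHMDS (2.1 equiv), THF, −78 °C, then 15, −78 °C; aq. NH4Cl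
Reagents that add atoms: none
Why: In this vinylogous Claisen-type acylation the dioxinone dienolate is acylated by acid chlorides at its exocyclic γ-carbon (chain bond C4–C5), and the surplus dienolate absorbs the acidic proton of the β-keto ester formed.

Step 10
Reactants: 11 (3R)-3-{(3R)-3-[2,4-bis(benzyloxy)-6-methylbenzoyloxy]butanoyloxy}butanoic acid; 17 allyl 4-(2,2-dimethyl-4-oxo-4H-1,3-dioxin-6-yl)-3-oxobutanoate
Product: 19 allyl 2-acyl-4-(2,2-dimethyl-4-oxo-4H-1,3-dioxin-6-yl)-3-oxobutanoate in which the 2-acyl group is the acyl residue of 11, via acyl chloride 18 (not isolated)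
Conditions: (COCl)2, DMF (cat.), CH2Cl2, 0 °C → rt, evaporate; then 17, MgCl2, pyridine, CH2Cl2, 0 °C → rt
Reagents that add atoms: none
Why: In this magnesium chloride/amine soft-enolisation C-acylation the chelated enolate of the β-keto ester carbon of 17 reacts on carbon (chain bond C6–C7) because the tricarbonyl product is held as a stable magnesium chelate, and the weak base should spare the β-acyloxy groups of 18.

Step 11
Reactants: 19 allyl tricarbonyl ester from step 10
Product: 21 (2R)-7-(2,2-dimethyl-4-oxo-4H-1,3-dioxin-6-yl)-4,6-dioxoheptan-2-yl (3R)-3-[2,4-bis(benzyloxy)-6-methylbenzoyloxy]butanoate, via tricarbonyl acid 20 (not isolated)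
Conditions: Pd(PPh3)4 (5 mol %), morpholine (2 equiv), THF, 0 °C → rt; used promptly
Reagents that add atoms: none
Why: Tsuji–Trost deallylation releases a β,β′-diketo acid that decarboxylates spontaneously at room temperature, a known way of unmasking diketo-dioxinones without strong base.

Step 12
Reactants: 22 5-bromoresorcinol
Product: 23 1,3-bis(benzyloxy)-5-bromobenzene
Conditions: BnBr (2.3 equiv), K2CO3, acetone, reflux
Reagents that add atoms: benzyl bromide, BrCc1ccccc1
Why: This is a Williamson etherification of two unhindered phenols, and the aryl bromide is inert to carbonate.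

Step 13
Reactants: 23 1,3-bis(benzyloxy)-5-bromobenzene; 24 (R)-propylene oxide
Product: 26 (2R)-1-[3,5-bis(benzyloxy)phenyl]propan-2-ol, via Grignard reagent 25 (not isolated)
Conditions: Mg, I2 (cat.), THF, 50 °C; then CuI (10 mol %), 24, −30 → 0 °C; aq. NH4Cl
Reagents that add atoms: none
Why: Copper-catalysed SN2 opening of a terminal epoxide by an aryl Grignard reagent takes place at the unsubstituted carbon, so the C–O bond at the stereocentre is untouched and the R configuration of 24 becomes that of unit E.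

Step 14
Reactants: 4 methyl (R)-3-hydroxybutanoate
Product: 27 methyl (3R)-3-(tert-butyldimethylsilyloxy)butanoate
Conditions: TBSCl, imidazole, DMF, rt
Reagents that add atoms: tert-butyldimethylsilyl chloride, CC(C)(C)[Si](C)(C)Cl
Why: Imidazole-promoted silylation of a secondary alcohol forms only an O–Si bond, so the R centre is retained.

Step 15
Reactants: 27 methyl (3R)-3-(tert-butyldimethylsilyloxy)butanoate
Product: 28 (3R)-3-(tert-butyldimethylsilyloxy)butanoic acid
Conditions: LiOH, THF/MeOH/H2O, 0 °C → rt; then dil. HCl to pH 4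
Reagents that add atoms: lithium hydroxide, [Li+].[OH-]
Why: Saponification of an unhindered methyl ester runs at or below room temperature, where the poor silyloxy leaving group should not eliminate, and acidification only to pH 4 keeps the silyl ether.

Step 16
Reactants: 28 (3R)-3-(tert-butyldimethylsilyloxy)butanoic acid; 26 (2R)-1-[3,5-bis(benzyloxy)phenyl]propan-2-ol
Product: 29 (2R)-1-[3,5-bis(benzyloxy)phenyl]propan-2-yl (3R)-3-(tert-butyldimethylsilyloxy)butanoate
Conditions: DCC, DMAP (cat.), CH2Cl2, 0 °C → rt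
Reagents that add atoms: none
Why: Steglich esterification joins an unhindered aliphatic acid to a secondary alcohol through the acylpyridinium ion, and both R centres are retained because neither C–O bond at carbon is broken.

Step 17
Reactants: 29 (2R)-1-[3,5-bis(benzyloxy)phenyl]propan-2-yl (3R)-3-(tert-butyldimethylsilyloxy)butanoate
Product: 30 (2R)-1-[3,5-bis(benzyloxy)phenyl]propan-2-yl (3R)-3-hydroxybutanoate
Conditions: HF·pyridine, THF, 0 °C → rt
Reagents that add atoms: none
Why: Fluoride-driven desilylation in a mildly acidic medium avoids the basic conditions that could provoke β-elimination of the hydroxy ester, and leaves the ester and benzyl ethers alone.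

Step 18
Reactants: 21 diketo-dioxinone carrying A–B; 30 D–E hydroxy ester
Product: 34 hansforester A tetrabenzyl ether (benzyl on the four phenols of rings A/E; ring C phenols free), via acylketene 31 (not isolated), via triketo ester 32 (not isolated), via cyclic aldol 33 (not isolated)
Conditions: 21, 30 (1.1 equiv), PhMe (0.1 M), 110 °C; concentrate; K2CO3 (2 equiv), CH2Cl2/i-PrOH, rt; then HCl (4 M in dioxane), rt
Reagents that add atoms: none
Why: At 110 °C the dioxinone of 21 undergoes a retro-hetero-Diels–Alder reaction, acetone leaves, and the secondary hydroxyl of 30 adds to the linear, sterically open ketene carbon of 31, so the acyl C–O bond of the C–D ester is in place (32) while its carbonyl still belongs to an open chain and not to a di-ortho-substituted arene. Carbonate then removes a proton from chain C2 (flanked by the new ester and the C3 ketone), C2 adds to the C7 ketone in a 6-(enolendo)-exo-trig aldol that creates the arene C1–C6 bond (33), and HCl eliminates one molecule of water, after which the C3 and C5 ketones tautomerise to the two phenols of ring C. The closest known reaction type is this very sequence, dioxinone thermolysis, alcohol capture of the acylketene and aldol aromatisation to a resorcylate ester, applied here to larger partners. No lasting stereocentre is formed, since the carbinol and methine centres of 33 are erased on aromatisation and none of the four R centres belongs to a bond that changes. The step needs capture by 30 rather than closure of 31 to a 4-hydroxy-2-pyranone, aldol folding C2→C7 rather than Claisen folding C6→C1, and survival of the A–B carboxylate on C9, β to the C7 ketone. A slight excess of 30 at fairly high concentration should secure the first, a weak base that cannot expel an alkoxide from the ester the second, and the third rests on the roughly ten pK units by which the C2, C4 and C6 protons outrank those at C8, so that only delocalised enolates form in which C7 no longer acidifies C8–H, while i-PrOH as co-solvent and anhydrous acid keep the four esters from exchange.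

Step 19
Reactants: 34 hansforester A tetrabenzyl ether
Product: 35 hansforester A
Conditions: H2 (1 atm), 10 % Pd/C, EtOAc/EtOH, rt
Reagents that add atoms: none
Why: Catalytic hydrogenolysis cleaves the four aryl benzyl ethers, whereas every ester C–O bond sits on an aliphatic or homobenzylic carbon and should be inert, so all four R centres persist.

**Compound list**

1 | orsellinic acid (2,4-dihydroxy-6-methylbenzoic acid) | Cc1cc(O)cc(O)c1C(=O)O | starting material
2 | benzyl 2,4-bis(benzyloxy)-6-methylbenzoate | Cc1cc(OCc2ccccc2)cc(OCc2ccccc2)c1C(=O)OCc1ccccc1 | intermediate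
3 | 2,4-bis(benzyloxy)-6-methylbenzoic acid | Cc1cc(OCc2ccccc2)cc(OCc2ccccc2)c1C(=O)O | intermediate
4 | methyl (R)-3-hydroxybutanoate | C[C@@H](O)CC(=O)OC | starting material
5 | allyl (R)-3-hydroxybutanoate | C[C@@H](O)CC(=O)OCC=C | intermediate
6 | 2,4-bis(benzyloxy)-6-methylbenzoyl chloride (not isolated) | Cc1cc(OCc2ccccc2)cc(OCc2ccccc2)c1C(=O)Cl | intermediate
7 | allyl (3R)-3-[2,4-bis(benzyloxy)-6-methylbenzoyloxy]butanoate (A–B allyl ester) | Cc1cc(OCc2ccccc2)cc(OCc2ccccc2)c1C(=O)O[C@H](C)CC(=O)OCC=C | intermediate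
8 | (3R)-3-[2,4-bis(benzyloxy)-6-methylbenzoyloxy]butanoic acid (A–B acid) | Cc1cc(OCc2ccccc2)cc(OCc2ccccc2)c1C(=O)O[C@H](C)CC(=O)O | intermediate
9 | (3R)-3-[2,4-bis(benzyloxy)-6-methylbenzoyloxy]butanoyl chloride (not isolated) | Cc1cc(OCc2ccccc2)cc(OCc2ccccc2)c1C(=O)O[C@H](C)CC(=O)Cl | intermediate
10 | allyl (3R)-3-{(3R)-3-[2,4-bis(benzyloxy)-6-methylbenzoyloxy]butanoyloxy}butanoate | Cc1cc(OCc2ccccc2)cc(OCc2ccccc2)c1C(=O)O[C@H](C)CC(=O)O[C@H](C)CC(=O)OCC=C | intermediate
11 | (3R)-3-{(3R)-3-[2,4-bis(benzyloxy)-6-methylbenzoyloxy]butanoyloxy}butanoic acid | Cc1cc(OCc2ccccc2)cc(OCc2ccccc2)c1C(=O)O[C@H](C)CC(=O)O[C@H](C)CC(=O)O | intermediate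
12 | Meldrum's acid (2,2-dimethyl-1,3-dioxane-4,6-dione) | CC1(C)OC(=O)CC(=O)O1 | starting material
13 | allyl hydrogen malonate | C=CCOC(=O)CC(=O)O | intermediate
14 | 2,2,6-trimethyl-4H-1,3-dioxin-4-one | CC1=CC(=O)OC(C)(C)O1 | starting material
15 | allyl 3-chloro-3-oxopropanoate (not isolated) | C=CCOC(=O)CC(=O)Cl | intermediate
16 | lithium dienolate of 14 (not isolated) | C=C1C=C(O[Li])OC(C)(C)O1 | intermediate
17 | allyl 4-(2,2-dimethyl-4-oxo-4H-1,3-dioxin-6-yl)-3-oxobutanoate | C=CCOC(=O)CC(=O)CC1=CC(=O)OC(C)(C)O1 | intermediate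
18 | acid chloride of 11 (not isolated) | Cc1cc(OCc2ccccc2)cc(OCc2ccccc2)c1C(=O)O[C@H](C)CC(=O)O[C@H](C)CC(=O)Cl | intermediate
19 | allyl 2-acyl-4-(2,2-dimethyl-4-oxo-4H-1,3-dioxin-6-yl)-3-oxobutanoate, acyl = acyl residue of 11 | Cc1cc(OCc2ccccc2)cc(OCc2ccccc2)c1C(=O)O[C@H](C)CC(=O)O[C@H](C)CC(=O)C(C(=O)OCC=C)C(=O)CC1=CC(=O)OC(C)(C)O1 | intermediate
20 | free tricarbonyl acid from 19 (not isolated) | Cc1cc(OCc2ccccc2)cc(OCc2ccccc2)c1C(=O)O[C@H](C)CC(=O)O[C@H](C)CC(=O)C(C(=O)O)C(=O)CC1=CC(=O)OC(C)(C)O1 | intermediate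
21 | (2R)-7-(2,2-dimethyl-4-oxo-4H-1,3-dioxin-6-yl)-4,6-dioxoheptan-2-yl (3R)-3-[2,4-bis(benzyloxy)-6-methylbenzoyloxy]butanoate (diketo-dioxinone carrying A–B) | Cc1cc(OCc2ccccc2)cc(OCc2ccccc2)c1C(=O)O[C@H](C)CC(=O)O[C@H](C)CC(=O)CC(=O)CC1=CC(=O)OC(C)(C)O1 | intermediate
22 | 5-bromoresorcinol | Oc1cc(O)cc(Br)c1 | starting material
23 | 1,3-bis(benzyloxy)-5-bromobenzene | Brc1cc(OCc2ccccc2)cc(OCc2ccccc2)c1 | intermediate
24 | (R)-propylene oxide | C[C@@H]1CO1 | starting material
25 | 3,5-bis(benzyloxy)phenylmagnesium bromide (not isolated) | Br[Mg]c1cc(OCc2ccccc2)cc(OCc2ccccc2)c1 | intermediate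
26 | (2R)-1-[3,5-bis(benzyloxy)phenyl]propan-2-ol | C[C@@H](O)Cc1cc(OCc2ccccc2)cc(OCc2ccccc2)c1 | intermediate
27 | methyl (3R)-3-(tert-butyldimethylsilyloxy)butanoate | C[C@@H](O[Si](C)(C)C(C)(C)C)CC(=O)OC | intermediate
28 | (3R)-3-(tert-butyldimethylsilyloxy)butanoic acid | C[C@@H](O[Si](C)(C)C(C)(C)C)CC(=O)O | intermediate
29 | (2R)-1-[3,5-bis(benzyloxy)phenyl]propan-2-yl (3R)-3-(tert-butyldimethylsilyloxy)butanoate | C[C@@H](O[Si](C)(C)C(C)(C)C)CC(=O)O[C@H](C)Cc1cc(OCc2ccccc2)cc(OCc2ccccc2)c1 | intermediate
30 | (2R)-1-[3,5-bis(benzyloxy)phenyl]propan-2-yl (3R)-3-hydroxybutanoate (D–E hydroxy ester) | C[C@@H](O)CC(=O)O[C@H](C)Cc1cc(OCc2ccccc2)cc(OCc2ccccc2)c1 | intermediate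
31 | triketo-ketene from 21 by loss of acetone (not isolated) | Cc1cc(OCc2ccccc2)cc(OCc2ccccc2)c1C(=O)O[C@H](C)CC(=O)O[C@H](C)CC(=O)CC(=O)CC(=O)C=C=O | intermediate
32 | open-chain 3,5,7-triketo ester of 30 (not isolated) | Cc1cc(OCc2ccccc2)cc(OCc2ccccc2)c1C(=O)O[C@H](C)CC(=O)O[C@H](C)CC(=O)CC(=O)CC(=O)CC(=O)O[C@H](C)CC(=O)O[C@H](C)Cc1cc(OCc2ccccc2)cc(OCc2ccccc2)c1 | intermediate
33 | cyclic aldol, 2-hydroxy-4,6-dioxocyclohexanecarboxylate (two transient ring centres undefined; not isolated) | Cc1cc(OCc2ccccc2)cc(OCc2ccccc2)c1C(=O)O[C@H](C)CC(=O)O[C@H](C)CC1(O)CC(=O)CC(=O)C1C(=O)O[C@H](C)CC(=O)O[C@H](C)Cc1cc(OCc2ccccc2)cc(OCc2ccccc2)c1 | intermediate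
34 | hansforester A tetrabenzyl ether (rings A and E benzylated, ring C phenols free) | Cc1cc(OCc2ccccc2)cc(OCc2ccccc2)c1C(=O)O[C@H](C)CC(=O)O[C@H](C)Cc1cc(O)cc(O)c1C(=O)O[C@H](C)CC(=O)O[C@H](C)Cc1cc(OCc2ccccc2)cc(OCc2ccccc2)c1 | intermediate
35 | hansforester A | Cc1cc(O)cc(O)c1C(=O)O[C@H](C)CC(=O)O[C@H](C)Cc1cc(O)cc(O)c1C(=O)O[C@H](C)CC(=O)O[C@H](C)Cc1cc(O)cc(O)c1 | target

**Counts and risks**

Total step count: 19.
Longest linear sequence: 10 steps from orsellinic acid (steps 1, 2, 4, 5, 6, 7, 10, 11, 18, 19).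

**Risk 1, step 18.**
- What may go wrong: E1cB expulsion of the A–B carboxylate from C9 once the C7 ketone meets base, self-closure of the ketene to a pyranone before the alcohol arrives, or Claisen-type misfolding.
- The fallback sets out from 28 (drawing 17, 30 and 9 from the main route) and comes back at 35. It keeps the same ring-C construction but puts a silyl ether, a much poorer leaving group, on C9 and attaches A–B afterwards.
- Oxalyl chloride converts 28 into (3R)-3-(tert-butyldimethylsilyloxy)butanoyl chloride F1. This C-acylates 17 under MgCl2/pyridine to the silyloxy allyl tricarbonyl ester F2.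
- Pd(PPh3)4/morpholine leads through the silyloxy tricarbonyl acid F3 to the silyloxy diketo-dioxinone F4.
- Thermolysis of F4 with 30 in toluene passes through the silyloxy acylketene F5 and the silyloxy triketo ester F6. Carbonate gives the silyloxy cyclic aldol F7, and acetic acid, chosen to spare the silyl ether, completes the silyloxy resorcylate F8.
- Benzylation (BnBr, K2CO3, acetone) gives the ring-C dibenzyl ether F9, and HF·pyridine frees the homobenzylic alcohol F10.
- Acylation of F10 with 9 and pyridine gives hansforester A hexabenzyl ether F11, and hydrogenolysis over Pd/C delivers 35.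

**Risk 2, step 10.**
- What may go wrong: dehydrochlorination of the acid chloride to a ketene followed by loss of the β-acyloxy group, or acylation on oxygen instead of carbon.
- The fallback sets out from 11 (with 13 and 16) and comes back at 19. It exchanges the roles of the two acyl partners so that no acid chloride bearing a β-acyloxy group is needed.
- Carbonyldiimidazole turns 11 into the acyl imidazolide F12. This undergoes the decarboxylative Claisen condensation (Masamune–Brooks reaction) with magnesium bis(allyl malonate) F13, made from 13 and Mg(OEt)2, to give the β-keto allyl ester F14.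
- Separately, dienolate 16 is carboxylated with CO2 to (2,2-dimethyl-4-oxo-4H-1,3-dioxin-6-yl)acetic acid F15, which oxalyl chloride converts into (2,2-dimethyl-4-oxo-4H-1,3-dioxin-6-yl)acetyl chloride F16.
- MgCl2/pyridine C-acylation of F14 with F16 gives 19, because its central carbon carries the same two acyl groups whichever is introduced last.

**Risk 3, step 4.**
- What may go wrong: sluggish acyl transfer at the di-ortho-substituted carbonyl, so that hydrolysis or symmetrical anhydride formation outruns esterification.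
- The fallback sets out from 3 and comes back at 7. It makes the ester bond at the carbinol carbon instead of at the hindered carbonyl.
- Purchased methyl (S)-3-hydroxybutanoate F17 is transesterified as in step 3 to allyl (S)-3-hydroxybutanoate F18.
- A Mitsunobu reaction (PPh3, DIAD, toluene, 0 °C) then lets the carboxylate of 3 displace the activated hydroxyl in an SN2 process with inversion, S to R, giving 7.

**Further compounds**

F1 | step 18 | (3R)-3-(tert-butyldimethylsilyloxy)butanoyl chloride | C[C@@H](O[Si](C)(C)C(C)(C)C)CC(=O)Cl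
F2 | step 18 | allyl 2-[(3R)-3-(tert-butyldimethylsilyloxy)butanoyl]-4-(2,2-dimethyl-4-oxo-4H-1,3-dioxin-6-yl)-3-oxobutanoate | C[C@@H](O[Si](C)(C)C(C)(C)C)CC(=O)C(C(=O)OCC=C)C(=O)CC1=CC(=O)OC(C)(C)O1
F3 | step 18 | free tricarbonyl acid from F2 | C[C@@H](O[Si](C)(C)C(C)(C)C)CC(=O)C(C(=O)O)C(=O)CC1=CC(=O)OC(C)(C)O1
F4 | step 18 | 6-[(6R)-6-(tert-butyldimethylsilyloxy)-2,4-dioxoheptyl]-2,2-dimethyl-4H-1,3-dioxin-4-one | C[C@@H](O[Si](C)(C)C(C)(C)C)CC(=O)CC(=O)CC1=CC(=O)OC(C)(C)O1
F5 | step 18 | silyloxy triketo-ketene from F4 | C[C@@H](O[Si](C)(C)C(C)(C)C)CC(=O)CC(=O)CC(=O)C=C=O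
F6 | step 18 | silyloxy 3,5,7-triketo ester of 30 | C[C@@H](O[Si](C)(C)C(C)(C)C)CC(=O)CC(=O)CC(=O)CC(=O)O[C@H](C)CC(=O)O[C@H](C)Cc1cc(OCc2ccccc2)cc(OCc2ccccc2)c1
F7 | step 18 | silyloxy cyclic aldol (two transient ring centres undefined) | C[C@@H](O[Si](C)(C)C(C)(C)C)CC1(O)CC(=O)CC(=O)C1C(=O)O[C@H](C)CC(=O)O[C@H](C)Cc1cc(OCc2ccccc2)cc(OCc2ccccc2)c1
F8 | step 18 | C–D–E resorcylate with silyl ether on the ring-C side chain and free ring-C phenols | C[C@@H](O[Si](C)(C)C(C)(C)C)Cc1cc(O)cc(O)c1C(=O)O[C@H](C)CC(=O)O[C@H](C)Cc1cc(OCc2ccccc2)cc(OCc2ccccc2)c1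
F9 | step 18 | ring-C dibenzyl ether of F8 | C[C@@H](O[Si](C)(C)C(C)(C)C)Cc1cc(OCc2ccccc2)cc(OCc2ccccc2)c1C(=O)O[C@H](C)CC(=O)O[C@H](C)Cc1cc(OCc2ccccc2)cc(OCc2ccccc2)c1
F10 | step 18 | homobenzylic alcohol from F9 | C[C@@H](O)Cc1cc(OCc2ccccc2)cc(OCc2ccccc2)c1C(=O)O[C@H](C)CC(=O)O[C@H](C)Cc1cc(OCc2ccccc2)cc(OCc2ccccc2)c1
F11 | step 18 | hansforester A hexabenzyl ether | Cc1cc(OCc2ccccc2)cc(OCc2ccccc2)c1C(=O)O[C@H](C)CC(=O)O[C@H](C)Cc1cc(OCc2ccccc2)cc(OCc2ccccc2)c1C(=O)O[C@H](C)CC(=O)O[C@H](C)Cc1cc(OCc2ccccc2)cc(OCc2ccccc2)c1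
F12 | step 10 | acyl imidazolide of 11 | Cc1cc(OCc2ccccc2)cc(OCc2ccccc2)c1C(=O)O[C@H](C)CC(=O)O[C@H](C)CC(=O)n1ccnc1
F13 | step 10 | magnesium bis(allyl malonate) | [Mg+2].[O-]C(=O)CC(=O)OCC=C.[O-]C(=O)CC(=O)OCC=C
F14 | step 10 | allyl (5R)-5-{(3R)-3-[2,4-bis(benzyloxy)-6-methylbenzoyloxy]butanoyloxy}-3-oxohexanoate | Cc1cc(OCc2ccccc2)cc(OCc2ccccc2)c1C(=O)O[C@H](C)CC(=O)O[C@H](C)CC(=O)CC(=O)OCC=C
F15 | step 10 | (2,2-dimethyl-4-oxo-4H-1,3-dioxin-6-yl)acetic acid | OC(=O)CC1=CC(=O)OC(C)(C)O1
F16 | step 10 | (2,2-dimethyl-4-oxo-4H-1,3-dioxin-6-yl)acetyl chloride | ClC(=O)CC1=CC(=O)OC(C)(C)O1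
F17 | step 4 | methyl (S)-3-hydroxybutanoate (purchased) | C[C@H](O)CC(=O)OC
F18 | step 4 | allyl (S)-3-hydroxybutanoate | C[C@H](O)CC(=O)OCC=C
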